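**Retrosynthetic overview**

- The plan rests on the E-trisubstituted alkene C7=C8(CH3), which lies next to the acetoxy carbon C6 inside the 12-membered ring (C1 to C11 plus C15). Such an allylic alcohol is what trans-hydrometalation and methylation of a propargylic alcohol deliver, so the ring is closed at a C7≡C8 triple bond and alkene geometry plays no part in the macrocyclisation.
- Target ⇒ (acetylation, C8–CH3 Negishi coupling, C8 iododesilylation, ruthenium trans-hydrosilylation, O-desilylation) ⇒ 12-membered cycloalkyne ⇒ (ring-closing alkyne metathesis, C7≡C8) ⇒ butenolide diyne with two methyl-capped alkynes.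
- Diyne ⇒ (B-alkyl Suzuki–Miyaura coupling, C3–C4) ⇒ vinyl butenolide plus an (S)-2-bromoallyl propargylic silyl ether. The ether comes from but-2-ynal by asymmetric 2-bromoallylboration, which sets C6.
- Vinyl butenolide ⇒ (catalyst-controlled allenylboration and lactonisation, C9–C10, sets C10) ⇒ ring A formyl ester ⇒ (formylation of an enol triflate, Dieckmann closure C11–C12) ⇒ acyclic diester from an iridium-catalysed allylic alkylation (C1–C15, sets C1).
- Order of ring formation: ring A (six-membered carbocycle), then the butenolide, then the 12-membered carbocycle.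

Key step: step 14

Remark: atoms carry verticillane numbers (C1 ring A methine, C15 the CMe2 carbon, C11 and C12 the butenolide β and α carbons, C10 the lactone CH–O, C4 the carbon bearing =CH2, C6 the oxygenated side-chain carbon); the antipodes of the chiral catalysts are assigned from the accepted transition-state models, and the mirror-image catalyst would be taken if a correlation showed the opposite sense.

**Route**

Step 1
Reactants: 1 methyl hex-5-enoate; 2 allyl methyl carbonate
Product: 3 methyl (5E)-7-[(methoxycarbonyl)oxy]hept-5-enoate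
Conditions: second-generation Hoveyda–Grubbs catalyst RuCl2(H2IMes)(=CH-C6H4-2-OiPr) (2 mol%), 2 (3 equiv), CH2Cl2, 40 °C
Reagents that add atoms: none
Why: Olefin cross-metathesis of two unhindered terminal alkenes, driven by loss of ethene and by the excess of 2, should give mainly the E-allylic carbonate, and neither the ester nor the carbonate interferes.

Step 2
Reactants: 3 methyl (5E)-7-[(methoxycarbonyl)oxy]hept-5-enoate; 4 1-methoxy-2-methyl-1-(trimethylsilyloxy)prop-1-ene
Product: 5 dimethyl (3S)-3-ethenyl-2,2-dimethylheptanedioate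
Conditions: [Ir(cod)Cl]2 (2 mol%), BINOL-derived N,N-bis(1-phenylethyl)phosphoramidite (4 mol%, antipode giving 3S), pre-activated with n-PrNH2, 4 (1.5 equiv), THF, rt to 50 °C
Reagents that add atoms: none
Why: Iridium-catalysed asymmetric allylic alkylation with a silyl ketene acetal is branched-selective, the methoxide released from the carbonate unmasks the ester enolate under nearly neutral conditions, and the cyclometalated chiral iridium complex fixes which face of the allyl unit is attacked, which sets C1 next to the new quaternary C15.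

Step 3
Reactants: 5 dimethyl (3S)-3-ethenyl-2,2-dimethylheptanedioate
Product: 6 methyl (4S)-4-ethenyl-3,3-dimethyl-2-oxocyclohexane-1-carboxylate (keto and enol forms)
Conditions: KOtBu (1.5 equiv), THF, 0 °C to rt; then 1 M HCl
Reagents that add atoms: none
Why: The Dieckmann condensation can run in one direction only, because C12 alone carries acidic hydrogens, and the six-membered β-keto ester is held as its enolate until the quench while C1 is not touched.

Step 4
Reactants: 6 methyl (4S)-4-ethenyl-3,3-dimethyl-2-oxocyclohexane-1-carboxylate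
Product: 7 methyl (4S)-4-ethenyl-3,3-dimethyl-2-(trifluoromethylsulfonyloxy)cyclohex-1-ene-1-carboxylate
Conditions: NaH, Et2O, 0 °C; Tf2O, −78 to 0 °C
Reagents that add atoms: triflic anhydride, O=S(=O)(OS(=O)(=O)C(F)(F)F)C(F)(F)F
Why: O-Sulfonylation of the sodium enolate of a cyclic β-keto ester gives the enol triflate, whose geometry is fixed by the ring and whose position is fixed by the quaternary C15.

Step 5
Reactants: 7 methyl (4S)-4-ethenyl-3,3-dimethyl-2-(trifluoromethylsulfonyloxy)cyclohex-1-ene-1-carboxylate
Product: 8 methyl (4S)-4-ethenyl-2-formyl-3,3-dimethylcyclohex-1-ene-1-carboxylate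
Conditions: Pd(PPh3)4 (5 mol%), LiCl (3 equiv), CO (3 atm), Bu3SnH (1.1 equiv, syringe pump), THF, 50 °C
Reagents that add atoms: carbon monoxide, [C-]#[O+]
Why: In this palladium-catalysed reductive carbonylation (Stille-type formylation) oxidative addition of the electron-poor vinyl triflate, CO insertion and hydride transfer from slowly added tin hydride give the enal, and the step is placed here because no alkyne that could be hydrostannylated is yet present.

Step 6
Reactants: 9 but-2-yn-1-ol
Product: 10 but-2-yn-1-yl methyl carbonate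
Conditions: ClCO2Me, pyridine, CH2Cl2, 0 °C
Reagents that add atoms: methyl chloroformate, COC(=O)Cl
Why: Acylation of an unhindered primary alcohol with a chloroformate is a routine carbonate synthesis.

Step 7
Reactants: 10 but-2-yn-1-yl methyl carbonate
Product: 11 2-(buta-2,3-dien-2-yl)-4,4,5,5-tetramethyl-1,3,2-dioxaborolane
Conditions: B2pin2, Cu(OtBu) (5 mol%), Xantphos (5 mol%), THF, rt
Reagents that add atoms: bis(pinacolato)diboron, CC1(C)OB(OC1(C)C)B1OC(C)(C)C(C)(C)O1
Why: In the copper-catalysed SN2' borylation of a propargylic carbonate the boryl copper species attacks the alkyne carbon remote from the leaving group, so the allenylboronate forms rather than its propargyl isomer.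

Step 8
Reactants: 8 methyl (4S)-4-ethenyl-2-formyl-3,3-dimethylcyclohex-1-ene-1-carboxylate; 11 2-(buta-2,3-dien-2-yl)-4,4,5,5-tetramethyl-1,3,2-dioxaborolane
Product: 13 (3R,5S)-3-(but-2-yn-1-yl)-5-ethenyl-4,4-dimethyl-4,5,6,7-tetrahydro-2-benzofuran-1(3H)-one, via O-boryl hydroxy ester 12 (not isolated)
Conditions: (R)-TRIP [(R)-3,3'-bis(2,4,6-triisopropylphenyl)-BINOL hydrogen phosphate] (10 mol%), 11 (1.5 equiv), 4 Å MS, toluene, −20 °C to rt; then PPTS (cat.), CH2Cl2, rt
Reagents that add atoms: none
Why: In the chiral phosphoric acid-catalysed allenylboration the closed SE2' transition state joins the CH2 terminus of the allene to C10 and so gives the methyl-capped homopropargylic alcohol directly, the (R)-acid directs attack to the Re face of the aldehyde and sets 10R by catalyst control because the remote C1 exerts little bias, and the borate then closes onto the cis ester to form the butenolide.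

Step 9
Reactants: 9 but-2-yn-1-ol
Product: 14 but-2-ynal
Conditions: activated MnO2 (excess), CH2Cl2, rt; filtered and concentrated cold
Reagents that add atoms: none
Why: MnO2 oxidation of a propargylic alcohol stops cleanly at the aldehyde.

Step 10
Reactants: 15 2,3-dibromoprop-1-ene
Product: 16 (2-bromoprop-2-en-1-yl)tributylstannane
Conditions: Bu3SnH, LiN(iPr)2, THF, 0 °C; then 15, −78 °C
Reagents that add atoms: tributyltin hydride, CCCC[SnH](CCCC)CCCC
Why: SN2 displacement by the stannyl anion takes place at the allylic bromide only, since the vinylic bromide is inert at low temperature.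

Step 11
Reactants: 14 but-2-ynal; 16 (2-bromoprop-2-en-1-yl)tributylstannane
Product: 18 (4S)-2-bromohept-1-en-5-yn-4-ol, via B-(2-bromoallyl)diazaborolidine 17 (not isolated)
Conditions: (1S,2S)-N,N'-ditosyl-1,2-diphenylethane-1,2-diamine, BBr3, CH2Cl2, 0 °C to rt, then vacuum; 16, CH2Cl2, rt; 14, −78 °C; pH 7 buffer
Reagents that add atoms: boron tribromide, BrB(Br)Br; (1S,2S)-N,N'-ditosyl-1,2-diphenylethane-1,2-diamine, Cc1ccc(cc1)S(=O)(=O)N[C@@H](c1ccccc1)[C@@H](NS(=O)(=O)c1ccc(C)cc1)c1ccccc1 (both end up in 17 only)
Why: In this asymmetric 2-bromoallylboration tin-to-boron exchange gives a chiral allylborane that adds through a chair transition state, the (S,S) sulfonamide controller directs it to the Si face of the ynal and sets 6S, and the route thereby avoids a β,γ-unsaturated ynone that could slip into conjugation.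

Step 12
Reactants: 18 (4S)-2-bromohept-1-en-5-yn-4-ol
Product: 19 [(4S)-2-bromohept-1-en-5-yn-4-yl]oxy(tert-butyl)dimethylsilane
Conditions: TBSCl, imidazole, DMF, rt
Reagents that add atoms: tert-butyldimethylsilyl chloride, CC(C)(C)[Si](C)(C)Cl
Why: Standard silylation of a secondary alcohol masks the propargylic oxygen, which an alkylidyne catalyst would not tolerate in free form.

Step 13
Reactants: 13 (3R,5S)-3-(but-2-yn-1-yl)-5-ethenyl-4,4-dimethyl-4,5,6,7-tetrahydro-2-benzofuran-1(3H)-one; 19 [(4S)-2-bromohept-1-en-5-yn-4-yl]oxy(tert-butyl)dimethylsilane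
Product: 21 (3R,5R)-3-(but-2-yn-1-yl)-5-[(5S)-5-(tert-butyldimethylsilyloxy)-3-methylideneoct-6-yn-1-yl]-4,4-dimethyl-4,5,6,7-tetrahydro-2-benzofuran-1(3H)-one (butenolide diyne), via B-alkyl-9-BBN adduct 20 (not isolated)
Conditions: 9-BBN (1.2 equiv), THF, 0 °C to rt; then 19, Pd(dppf)Cl2 (5 mol%), AsPh3 (10 mol%), K3PO4 (aq, 1.5 equiv), DMF, rt
Reagents that add atoms: 9-borabicyclo[3.3.1]nonane, B1C2CCCC1CCC2 (ends up in 20 only)
Why: 9-BBN hydroborates a monosubstituted alkene faster than an internal alkyne, the B-alkyl Suzuki–Miyaura coupling with the 2-bromoalkene then forms C3–C4 with the C4=CH2 group already in place, and a small excess of phosphate at room temperature should leave the acidic C10–H untouched.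

Step 14
Reactants: 21 butenolide diyne (1R,6S,10R; C6 TBS ether)
Product: 22 12-membered cycloalkyne (1R,6S,10R): ring A butenolide bridged from C1 to C10 by C2H2–C3H2–C4(=CH2)–C5H2–C6H(OTBS)–C7≡C8–C9H2
Conditions: [Mo(≡C-C6H4-4-OMe)(OSiPh3)3] (15 mol%), 5 Å MS, toluene (1 mM), 80 °C
Reagents that add atoms: none
Why: The molybdenum alkylidyne adds to one methyl-capped alkyne in a [2+2] manner, the metallacyclobutadiene cycloreverts to a substrate-bound alkylidyne, and this engages the second alkyne of the same molecule through a second metallacyclobutadiene, which releases 22 and the propagating ethylidyne, so that but-2-yne is the only other product. The closest known reaction type is ring-closing alkyne metathesis of methyl-capped diynes with triarylsilanolate molybdenum alkylidynes, established for rings of twelve and more members that carry esters, silyl ethers and alkenes. The one ring that closes is the 12-membered carbocycle C1 to C11 plus C15, formed end to end by the C7≡C8 bond as a bridge across ring A, a size that can still hold the linear C6–C7≡C8–C9 unit. No stereocentre is created, and C1, C6 and C10 lie outside the reacting bonds and are carried through unchanged. The step needs chemoselectivity for alkynes over the C4=CH2 and C11=C12 alkenes and the lactone, which the alkylidyne provides by its nature, and it needs closure to outrun oligomerisation, which is secured by the placement of the C2 and C9 arms on the same face of the bicyclic butenolide, by high dilution and by trapping of but-2-yne in the sieves. The bulky C6 silyl ether keeps the propargylic oxygen from binding to the Lewis-acidic metal or being ionised by it.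

Step 15
Reactants: 22 12-membered cycloalkyne (C6 TBS ether)
Product: 23 12-membered cycloalkynol (1R,6S,10R) with free C6 hydroxyl
Conditions: HF·pyridine, pyridine, THF, 0 °C to rt
Reagents that add atoms: none
Why: Fluoride-mediated silyl ether cleavage in a buffered acidic medium avoids the basic fluoride sources that could deprotonate C10.

Step 16
Reactants: 23 12-membered cycloalkynol
Product: 24 (7Z)-8-(benzyldimethylsilyl) cycloalkenol (1R,6S,10R) with silicon on C8 cis to C6
Conditions: [Cp*Ru(MeCN)3]PF6 (10 mol%), BnMe2SiH (1.2 equiv), CH2Cl2, 0 °C to rt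
Reagents that add atoms: benzyldimethylsilane, C[SiH](C)Cc1ccccc1
Why: Ruthenium-catalysed trans-hydrosilylation adds H and Si to opposite faces of the alkyne as an intrinsic feature of the cationic catalyst, the propargylic C6 oxygen sends hydrogen to C7 and silicon to the distal C8, and simple alkenes and the lactone are not touched.

Step 17
Reactants: 24 (7Z)-8-(benzyldimethylsilyl) cycloalkenol
Product: 25 (7Z)-8-iodo cycloalkenol (1R,6S,10R)
Conditions: NIS (1.1 equiv), 2,6-lutidine, (CF3)2CHOH, 0 °C, dark
Reagents that add atoms: N-iodosuccinimide, O=C1CCC(=O)N1I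
Why: Iododesilylation is an ipso substitution that proceeds with retention in this weakly nucleophilic solvent, and it should win over the C4=CH2 alkene because iodonium formation there is reversible whereas loss of silicon makes attack at C8 irreversible.

Step 18
Reactants: 25 (7Z)-8-iodo cycloalkenol
Product: 26 (7E)-8-methyl cycloalkenol (1R,6S,10R), the C6 alcohol of the target
Conditions: Me2Zn (3 equiv), Pd(PPh3)4 (5 mol%), THF, 0 °C to rt
Reagents that add atoms: dimethylzinc, C[Zn]C
Why: Negishi coupling of an alkenyl iodide proceeds with retention, so CH3 ends up cis to C6 and C9 trans to it (E), and the step is run before acetylation so that zerovalent palladium never meets an allylic acetate.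

Step 19
Reactants: 26 (7E)-8-methyl cycloalkenol
Product: 27 target CNP0289913.1 (1R,6S,10R,7E)
Conditions: Ac2O, pyridine, DMAP (cat.), CH2Cl2, 0 °C to rt
Reagents that add atoms: acetic anhydride, CC(=O)OC(C)=O
Why: Acylation of the secondary allylic alcohol under mild amine catalysis takes place at oxygen and leaves the C6 configuration unchanged.

**Compound list**

1 | methyl hex-5-enoate | C=CCCCC(=O)OC | starting material
2 | allyl methyl carbonate | C=CCOC(=O)OC | starting material
3 | methyl (5E)-7-[(methoxycarbonyl)oxy]hept-5-enoate | COC(=O)CCC/C=C/COC(=O)OC | intermediate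
4 | 1-methoxy-2-methyl-1-(trimethylsilyloxy)prop-1-ene | COC(O[Si](C)(C)C)=C(C)C | starting material
5 | dimethyl (3S)-3-ethenyl-2,2-dimethylheptanedioate | C=C[C@H](CCCC(=O)OC)C(C)(C)C(=O)OC | intermediate
6 | methyl (4S)-4-ethenyl-3,3-dimethyl-2-oxocyclohexane-1-carboxylate | COC(=O)C1CC[C@@H](C=C)C(C)(C)C1=O | intermediate
7 | methyl (4S)-4-ethenyl-3,3-dimethyl-2-(trifluoromethylsulfonyloxy)cyclohex-1-ene-1-carboxylate | COC(=O)C1=C(OS(=O)(=O)C(F)(F)F)C(C)(C)[C@H](C=C)CC1 | intermediate
8 | methyl (4S)-4-ethenyl-2-formyl-3,3-dimethylcyclohex-1-ene-1-carboxylate | COC(=O)C1=C(C=O)C(C)(C)[C@H](C=C)CC1 | intermediate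
9 | but-2-yn-1-ol | CC#CCO | starting material
10 | but-2-yn-1-yl methyl carbonate | CC#CCOC(=O)OC | intermediate
11 | 2-(buta-2,3-dien-2-yl)-4,4,5,5-tetramethyl-1,3,2-dioxaborolane | C=C=C(C)B1OC(C)(C)C(C)(C)O1 | intermediate
12 | O-boryl hydroxy ester: methyl (4S)-4-ethenyl-3,3-dimethyl-2-[(1R)-1-(pinacolboryloxy)pent-3-yn-1-yl]cyclohex-1-ene-1-carboxylate | COC(=O)C1=C([C@@H](CC#CC)OB2OC(C)(C)C(C)(C)O2)C(C)(C)[C@H](C=C)CC1 | intermediate
13 | (3R,5S)-3-(but-2-yn-1-yl)-5-ethenyl-4,4-dimethyl-4,5,6,7-tetrahydro-2-benzofuran-1(3H)-one | C=C[C@@H]1CCC2=C([C@@H](CC#CC)OC2=O)C1(C)C | intermediate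
14 | but-2-ynal | CC#CC=O | intermediate
15 | 2,3-dibromoprop-1-ene | C=C(Br)CBr | starting material
16 | (2-bromoprop-2-en-1-yl)tributylstannane | C=C(Br)C[Sn](CCCC)(CCCC)CCCC | intermediate
17 | (4S,5S)-2-(2-bromoprop-2-en-1-yl)-4,5-diphenyl-1,3-ditosyl-1,3,2-diazaborolidine | C=C(Br)CB1N(S(=O)(=O)c2ccc(C)cc2)[C@@H](c2ccccc2)[C@H](c2ccccc2)N1S(=O)(=O)c1ccc(C)cc1 | intermediate
18 | (4S)-2-bromohept-1-en-5-yn-4-ol | CC#C[C@@H](O)CC(Br)=C | intermediate
19 | [(4S)-2-bromohept-1-en-5-yn-4-yl]oxy(tert-butyl)dimethylsilane | CC#C[C@@H](O[Si](C)(C)C(C)(C)C)CC(Br)=C | intermediate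
20 | B-alkyl-9-BBN adduct of 13 (boron on C3) | B1(CC[C@@H]2CCC3=C([C@@H](CC#CC)OC3=O)C2(C)C)C2CCCC1CCC2 | intermediate
21 | butenolide diyne (1R,6S,10R), C6 TBS ether | CC#C[C@@H](O[Si](C)(C)C(C)(C)C)CC(=C)CC[C@@H]1CCC2=C([C@@H](CC#CC)OC2=O)C1(C)C | intermediate
22 | 12-membered cycloalkyne (1R,6S,10R), C6 TBS ether | C=C1CC[C@@H]2CCC3=C([C@@H](CC#C[C@@H](O[Si](C)(C)C(C)(C)C)C1)OC3=O)C2(C)C | intermediate
23 | 12-membered cycloalkynol (1R,6S,10R) | C=C1CC[C@@H]2CCC3=C([C@@H](CC#C[C@@H](O)C1)OC3=O)C2(C)C | intermediate
24 | (7Z)-8-(benzyldimethylsilyl) cycloalkenol (1R,6S,10R) | C=C1CC[C@@H]2CCC3=C([C@@H](C/C([Si](C)(C)Cc4ccccc4)=C/[C@@H](O)C1)OC3=O)C2(C)C | intermediate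
25 | (7Z)-8-iodo cycloalkenol (1R,6S,10R) | C=C1CC[C@@H]2CCC3=C([C@@H](C/C(I)=C/[C@@H](O)C1)OC3=O)C2(C)C | intermediate
26 | (7E)-8-methyl cycloalkenol (1R,6S,10R) | C=C1CC[C@@H]2CCC3=C([C@@H](C/C(C)=C/[C@@H](O)C1)OC3=O)C2(C)C | intermediate
27 | CNP0289913.1 (1R,6S,10R,7E) | C=C1CC[C@@H]2CCC3=C([C@@H](C/C(C)=C/[C@@H](OC(C)=O)C1)OC3=O)C2(C)C | target

**Step count**

Total step count: 19. Longest linear sequence: 13 steps (steps 1 to 5, 8 and 13 to 19).

**Steps most likely to fail**

**Step 14 (ring closure).** Intermolecular metathesis may outrun closure, or the reversible reaction may drain into oligomers, if bridging ring A with a ring that holds a linear four-carbon unit costs too much strain.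

The fallback inverts the order of the two unions, so that the ring is closed by an irreversible coupling while the alkyne stays as the masked alkene. It sets out from 13 and 19.
- Alkyne cross-metathesis with the same molybdenum alkylidyne and an excess of 19 forms C7≡C8 intermolecularly. This gives the bromo enyne F1.
- 9-BBN hydroborates the vinyl group of F1 to the borane F2.
- Slow addition of F2 to Pd(dppf)Cl2, AsPh3 and K3PO4 at high dilution closes C3–C4 by an intramolecular B-alkyl Suzuki–Miyaura macrocyclisation.

The route is rejoined at 22.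

**Step 8 (C10).** Addition to the aldehyde, which is flanked by the quaternary C15 and the ester, may be slow. Uncatalysed background addition could then erode the facial selectivity. The methyl group on the boron-bearing carbon may also fit the catalyst pocket poorly.

The fallback sets out from 8 and separates C–C bond formation from capping.
- The parent, commercial allenylboronic acid pinacol ester is added under the same (R)-TRIP catalysis. This gives the O-boryl hydroxy ester F3, which lactonises to the terminal alkyne butenolide F4.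
- NIS with AgNO3 (cat.) in acetone converts F4 into the iodoalkyne F5 without base.
- A Negishi coupling with MeZnCl and Pd(PPh3)4 installs the methyl cap.

The route is rejoined at 13.

**Step 17 (silicon to iodine).** Electrophilic iodine may be consumed by the more electron-rich C4=CH2 alkene. Alternatively, the ipso substitution may lose geometry through a long-lived β-silyl cation next to the electron-poor C6.

The fallback avoids any electrophilic halogen and sets out from 22.
- Ruthenium-catalysed trans-hydrostannation ([Cp*Ru(MeCN)3]PF6, Bu3SnH) is run on the silyl ether, whose bulk should steer tin to C8. This gives the (7Z)-8-stannyl silyl ether F6.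
- A copper-assisted methyl-Stille coupling (MeI, Pd(PPh3)4, Cu(thiophene-2-carboxylate), [Ph2PO2][NBu4], DMF, rt) turns the C–Sn bond directly into C–CH3 with retention. This gives the (7E)-8-methyl silyl ether F7.
- HF·pyridine frees the alcohol.

The route is rejoined at 26.

**Further compounds**

F1 | step 14 | bromo enyne: vinyl butenolide carrying C9H2–C8≡C7–C6H(OTBS)–C5H2–C4(Br)=CH2 | C=C[C@@H]1CCC2=C([C@@H](CC#C[C@@H](O[Si](C)(C)C(C)(C)C)CC(Br)=C)OC2=O)C1(C)C
F2 | step 14 | B-alkyl-9-BBN adduct of F1 (boron on C3) | B1(CC[C@@H]2CCC3=C([C@@H](CC#C[C@@H](O[Si](C)(C)C(C)(C)C)CC(Br)=C)OC3=O)C2(C)C)C2CCCC1CCC2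
F3 | step 8 | O-boryl hydroxy ester with terminal alkyne | COC(=O)C1=C([C@@H](CC#C)OB2OC(C)(C)C(C)(C)O2)C(C)(C)[C@H](C=C)CC1
F4 | step 8 | (3R,5S)-5-ethenyl-4,4-dimethyl-3-(prop-2-yn-1-yl)-4,5,6,7-tetrahydro-2-benzofuran-1(3H)-one | C=C[C@@H]1CCC2=C([C@@H](CC#C)OC2=O)C1(C)C
F5 | step 8 | (3R,5S)-5-ethenyl-3-(3-iodoprop-2-yn-1-yl)-4,4-dimethyl-4,5,6,7-tetrahydro-2-benzofuran-1(3H)-one | C=C[C@@H]1CCC2=C([C@@H](CC#CI)OC2=O)C1(C)C
F6 | step 17 | (7Z)-8-(tributylstannyl) cycloalkene, C6 TBS ether | C=C1CC[C@@H]2CCC3=C([C@@H](C/C([Sn](CCCC)(CCCC)CCCC)=C/[C@@H](O[Si](C)(C)C(C)(C)C)C1)OC3=O)C2(C)C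
F7 | step 17 | (7E)-8-methyl cycloalkene, C6 TBS ether | C=C1CC[C@@H]2CCC3=C([C@@H](C/C(C)=C/[C@@H](O[Si](C)(C)C(C)(C)C)C1)OC3=O)C2(C)C
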